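**Plan**

- Retrosynthesis: the C3–OH bond and the C2–H/C3–H pair are removed first (dihydroflavonol → flavanone → flavone). Ring C is then cut at C4a–C4, C4–C3 and O1–C2, and finally the two aryl–prenyl bonds at C6 and C8 are cut.
- Enabling feature: C4 is a lone carbonyl carbon held between C4a of ring A and the C3–C2–ring B unit, and O1 sits ortho to C4a. Ring C is therefore the sum of an ortho-iodophenol, CO and an arylacetylene.
- Forward: resorcinol is triiodinated, MOM-protected and prenylated twice by iodine–magnesium exchange, the third iodide staying at the future C4a. Ring C then closes in one pot with CO and the TIPS-protected ring-B alkyne.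
- Stereochemistry: C2 comes from a ligand-controlled copper hydride conjugate reduction of the flavone. C3 comes from substrate control, oxygen being delivered to the silyl enol ether anti to the C2 aryl group (2,3-trans).
- Protecting groups: MOM during the metalations, TIPS from the annulation onwards, removed last with buffered fluoride so that neither the prenyl groups nor the ketol see acid or base.

Key step: step 7

Assumption: (S)-DTBM-SEGPHOS–CuH is taken to deliver hydride to the C2 face that gives the 2S flavanone; the sense is set by the ligand enantiomer, so the (R)-ligand is the drop-in alternative if a test on the parent flavone shows the reverse.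

**Route**

Step 1
Reactants: 1 resorcinol
Product: 2 2,4,6-triiodobenzene-1,3-diol
Conditions: ICl (3.1 equiv), 1 M aq. HCl, rt
Reagents that add atoms: iodine monochloride, ClI
Why: Exhaustive electrophilic aromatic iodination at the three positions that are ortho or para to both hydroxyl groups is the classical halogenation of resorcinol.

Step 2
Reactants: 2 2,4,6-triiodobenzene-1,3-diol
Product: 3 1,3,5-triiodo-2,4-bis(methoxymethoxy)benzene
Conditions: MOMCl (3 equiv), i-Pr2NEt (4 equiv), CH2Cl2, 0 °C → rt
Reagents that add atoms: chloromethyl methyl ether, COCCl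
Why: Williamson-type acetalisation of the acidic iodophenols installs MOM ethers, which stabilise an ortho aryl–magnesium bond by chelation and cannot migrate from oxygen to carbon as a silyl group would.

Step 3
Reactants: 3 1,3,5-triiodo-2,4-bis(methoxymethoxy)benzene, 4 prenyl bromide
Product: 6 1,5-diiodo-2,4-bis(methoxymethoxy)-3-(3-methylbut-2-en-1-yl)benzene, via inner arylmagnesium chloride 5 (not isolated)
Conditions: i-PrMgCl·LiCl (1.05 equiv), THF, −40 °C; then CuI (10 mol %), prenyl bromide (1.3 equiv), −40 → 0 °C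
Reagents that add atoms: none
Why: Iodine–magnesium exchange should be fastest at the iodide flanked by both MOM ethers, where the carbanion is doubly chelated and inductively stabilised (the site that directed metalation of resorcinol bis-MOM ether also selects), and the copper-catalysed SN2 allylation of the aryl Grignard then occurs at the unhindered primary carbon of prenyl bromide.

Step 4
Reactants: 6 1,5-diiodo-2,4-bis(methoxymethoxy)-3-(3-methylbut-2-en-1-yl)benzene, 4 prenyl bromide
Product: 8 1-iodo-2,4-bis(methoxymethoxy)-3,5-bis(3-methylbut-2-en-1-yl)benzene, via outer arylmagnesium chloride 7 (not isolated)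
Conditions: i-PrMgCl·LiCl (1.1 equiv), THF, −20 → 0 °C; then CuI (10 mol %), prenyl bromide (1.3 equiv), 0 °C
Reagents that add atoms: none
Why: The two remaining iodides are equivalent by symmetry and the first exchange deactivates the ring towards a second, so the same exchange–copper-catalysed allylation replaces one iodide by prenyl and keeps the other as the handle for carbonylation.

Step 5
Reactants: 8 1-iodo-2,4-bis(methoxymethoxy)-3,5-bis(3-methylbut-2-en-1-yl)benzene
Product: 9 4-iodo-2,6-bis(3-methylbut-2-en-1-yl)benzene-1,3-diol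
Conditions: 3 M aq. HCl, MeOH, 45 °C
Reagents that add atoms: none
Why: Acid-catalysed transacetalisation to methanol frees both phenols under dilute-acid conditions that ortho-prenyl phenols routinely survive, their cyclisation to chromans needing stronger acid.

Step 6
Reactants: 10 4-ethynylphenol
Product: 11 (4-ethynylphenoxy)triisopropylsilane
Conditions: TIPSCl (1.2 equiv), imidazole, DMF, rt
Reagents that add atoms: triisopropylsilyl chloride, CC(C)[Si](Cl)(C(C)C)C(C)C
Why: Standard silylation of a phenol with a silyl chloride and imidazole gives a TIPS ether robust enough for the hot secondary amine of the next step.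

Step 7
Reactants: 9 4-iodo-2,6-bis(3-methylbut-2-en-1-yl)benzene-1,3-diol, 11 (4-ethynylphenoxy)triisopropylsilane, 12 carbon monoxide
Product: 15 7-hydroxy-6,8-bis(3-methylbut-2-en-1-yl)-2-[4-(triisopropylsilyloxy)phenyl]-4H-chromen-4-one, via hydroxyaryl ynone 13 (not isolated), via diethylamino enone 14 (not isolated)
Conditions: PdCl2(dppf) (5 mol %), CO (10 bar), Et2NH, 80 °C, no copper
Reagents that add atoms: none
Why: Pd(0) inserts into the C–I bond of 9, CO insertion gives the aroyl–palladium species, and copper-free alkynylation with 11 followed by reductive elimination forms C4a–C4 and C4–C3 in the ynone 13. Diethylamine then adds to the alkyne carbon remote from the carbonyl to give the enaminone 14, and the ortho phenol displaces the amine at that same carbon by addition–elimination, forming O1–C2. The closest known reaction type is the palladium-catalysed carbonylative Sonogashira coupling–cyclisation of ortho-iodophenols with terminal alkynes to flavones. Ring C closes in a 6-endo-dig sense with respect to the ynone and no stereocentre is created. Two selectivities are needed: CO insertion must precede alkynylation, which CO pressure and the absence of copper secure against direct coupling to a 2-arylbenzofuran, and closure must be 6-endo and not 5-exo (aurone), which the secondary amine secures by occupying C2 as an enamine so that oxygen can only enter there. The second hydroxyl of 9 lies para to the acyl group, cannot reach the ynone and is carried through free, while the prenyl alkenes are inert to Pd(0) and CO.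

Step 8
Reactants: 15 7-hydroxy-6,8-bis(3-methylbut-2-en-1-yl)-2-[4-(triisopropylsilyloxy)phenyl]-4H-chromen-4-one
Product: 16 6,8-bis(3-methylbut-2-en-1-yl)-7-(triisopropylsilyloxy)-2-[4-(triisopropylsilyloxy)phenyl]-4H-chromen-4-one
Conditions: TIPSOTf (1.3 equiv), 2,6-lutidine, CH2Cl2, 0 °C → rt
Reagents that add atoms: triisopropylsilyl trifluoromethanesulfonate, CC(C)[Si](OS(=O)(=O)C(F)(F)F)(C(C)C)C(C)C
Why: The only free hydroxyl, an acidic vinylogous-acid OH between two prenyl groups, is silylated by the silyl triflate with a hindered base, and any 4'-phenol bared in step 7 would be re-silylated in the same operation.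

Step 9
Reactants: 16 6,8-bis(3-methylbut-2-en-1-yl)-7-(triisopropylsilyloxy)-2-[4-(triisopropylsilyloxy)phenyl]-4H-chromen-4-one
Product: 18 (2S)-6,8-bis(3-methylbut-2-en-1-yl)-7-(triisopropylsilyloxy)-2-[4-(triisopropylsilyloxy)phenyl]chroman-4-one, via diethoxymethylsilyl enol ether 17 (not isolated)
Conditions: Cu(OAc)2·H2O (5 mol %), (S)-DTBM-SEGPHOS (5.5 mol %), (EtO)2MeSiH (3 equiv), toluene, 0 °C → rt; then 1 M HCl, THF, 0 °C
Reagents that add atoms: none
Why: Copper hydride asymmetric conjugate reduction of a β,β-disubstituted enone, here a 2-substituted chromen-4-one, delivers hydride to C2 from the face selected by the chiral bisphosphine, the enolate is held as silyl enol ether 17 so that the ketone escapes 1,2-reduction, and the isolated trisubstituted prenyl alkenes are not hydrocuprated.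

Step 10
Reactants: 18 (2S)-6,8-bis(3-methylbut-2-en-1-yl)-7-(triisopropylsilyloxy)-2-[4-(triisopropylsilyloxy)phenyl]chroman-4-one
Product: 19 (2S)-6,8-bis(3-methylbut-2-en-1-yl)-7-(triisopropylsilyloxy)-2-[4-(triisopropylsilyloxy)phenyl]-4-(trimethylsilyloxy)-2H-chromene
Conditions: TMSOTf (1.5 equiv), Et3N (3 equiv), CH2Cl2, 0 °C; non-aqueous work-up, used crude
Reagents that add atoms: trimethylsilyl trifluoromethanesulfonate, C[Si](C)(C)OS(=O)(=O)C(F)(F)F
Why: Soft enolisation with silyl triflate and amine forms the enol ether without a free metal enolate, the species that would expel the C2 aryloxide by E1cB ring opening and erase the C2 centre.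

Step 11
Reactants: 19 (2S)-6,8-bis(3-methylbut-2-en-1-yl)-7-(triisopropylsilyloxy)-2-[4-(triisopropylsilyloxy)phenyl]-4-(trimethylsilyloxy)-2H-chromene
Product: 21 (2R,3R)-3-hydroxy-6,8-bis(3-methylbut-2-en-1-yl)-7-(triisopropylsilyloxy)-2-[4-(triisopropylsilyloxy)phenyl]chroman-4-one, via siloxy epoxide 20 (not isolated)
Conditions: trans-2-(phenylsulfonyl)-3-phenyloxaziridine (1.2 equiv), CHCl3, rt; then 1 M HCl, THF, 0 °C
Reagents that add atoms: trans-2-(phenylsulfonyl)-3-phenyloxaziridine, O=S(=O)(c1ccccc1)N1OC1c1ccccc1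
Why: In this Rubottom-type oxidation with a Davis N-sulfonyloxaziridine the electron-rich siloxy alkene should take up oxygen much faster than the trialkyl prenyl alkenes, oxygen enters C3 anti to the C2 aryl group, and acid opening of 20 gives the 2,3-trans ketol, which is also the thermodynamic C3 epimer.

Step 12
Reactants: 21 (2R,3R)-3-hydroxy-6,8-bis(3-methylbut-2-en-1-yl)-7-(triisopropylsilyloxy)-2-[4-(triisopropylsilyloxy)phenyl]chroman-4-one
Product: 22 Lespeflorin B2, (2R,3R)-3,7-dihydroxy-2-(4-hydroxyphenyl)-6,8-bis(3-methylbut-2-en-1-yl)chroman-4-one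
Conditions: TBAF (2.5 equiv), AcOH (2.5 equiv), THF, 0 °C
Reagents that add atoms: none
Why: Fluoride cleaves both aryl silyl ethers while the acetic acid buffer keeps the phenols protonated, so neither retro-oxa-Michael opening at C2 nor C3 epimerisation is triggered and the prenyl groups never meet the acid that would cyclise them onto the 7-OH.

**Compound list**

1 | resorcinol (benzene-1,3-diol) | Oc1cccc(O)c1 | starting material
2 | 2,4,6-triiodobenzene-1,3-diol | Oc1c(I)cc(I)c(O)c1I | intermediate
3 | 1,3,5-triiodo-2,4-bis(methoxymethoxy)benzene | COCOc1c(I)cc(I)c(OCOC)c1I | intermediate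
4 | prenyl bromide (1-bromo-3-methylbut-2-ene) | CC(C)=CCBr | starting material
5 | [3,5-diiodo-2,6-bis(methoxymethoxy)phenyl]magnesium chloride | COCOc1c(I)cc(I)c(OCOC)c1[Mg]Cl | intermediate (not isolated)
6 | 1,5-diiodo-2,4-bis(methoxymethoxy)-3-(3-methylbut-2-en-1-yl)benzene | COCOc1c(I)cc(I)c(OCOC)c1CC=C(C)C | intermediate
7 | [5-iodo-2,4-bis(methoxymethoxy)-3-(3-methylbut-2-en-1-yl)phenyl]magnesium chloride | COCOc1c([Mg]Cl)cc(I)c(OCOC)c1CC=C(C)C | intermediate (not isolated)
8 | 1-iodo-2,4-bis(methoxymethoxy)-3,5-bis(3-methylbut-2-en-1-yl)benzene | COCOc1c(CC=C(C)C)cc(I)c(OCOC)c1CC=C(C)C | intermediate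
9 | 4-iodo-2,6-bis(3-methylbut-2-en-1-yl)benzene-1,3-diol | Oc1c(I)cc(CC=C(C)C)c(O)c1CC=C(C)C | intermediate
10 | 4-ethynylphenol | C#Cc1ccc(O)cc1 | starting material
11 | (4-ethynylphenoxy)triisopropylsilane | C#Cc1ccc(O[Si](C(C)C)(C(C)C)C(C)C)cc1 | intermediate
12 | carbon monoxide | [C-]#[O+] | starting material
13 | 1-[2,4-dihydroxy-3,5-bis(3-methylbut-2-en-1-yl)phenyl]-3-[4-(triisopropylsilyloxy)phenyl]prop-2-yn-1-one | Oc1c(C(=O)C#Cc2ccc(O[Si](C(C)C)(C(C)C)C(C)C)cc2)cc(CC=C(C)C)c(O)c1CC=C(C)C | intermediate (not isolated)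
14 | (E)-3-(diethylamino)-1-[2,4-dihydroxy-3,5-bis(3-methylbut-2-en-1-yl)phenyl]-3-[4-(triisopropylsilyloxy)phenyl]prop-2-en-1-one | Oc1c(C(=O)/C=C(/N(CC)CC)c2ccc(O[Si](C(C)C)(C(C)C)C(C)C)cc2)cc(CC=C(C)C)c(O)c1CC=C(C)C | intermediate (not isolated)
15 | 7-hydroxy-6,8-bis(3-methylbut-2-en-1-yl)-2-[4-(triisopropylsilyloxy)phenyl]-4H-chromen-4-one | CC(C)=CCc1cc2c(c(CC=C(C)C)c1O)OC(c1ccc(O[Si](C(C)C)(C(C)C)C(C)C)cc1)=CC2=O | intermediate
16 | 6,8-bis(3-methylbut-2-en-1-yl)-7-(triisopropylsilyloxy)-2-[4-(triisopropylsilyloxy)phenyl]-4H-chromen-4-one | CC(C)=CCc1cc2c(c(CC=C(C)C)c1O[Si](C(C)C)(C(C)C)C(C)C)OC(c1ccc(O[Si](C(C)C)(C(C)C)C(C)C)cc1)=CC2=O | intermediate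
17 | (2S)-4-[diethoxy(methyl)silyloxy]-6,8-bis(3-methylbut-2-en-1-yl)-7-(triisopropylsilyloxy)-2-[4-(triisopropylsilyloxy)phenyl]-2H-chromene | CC(C)=CCc1cc2c(c(CC=C(C)C)c1O[Si](C(C)C)(C(C)C)C(C)C)O[C@H](c1ccc(O[Si](C(C)C)(C(C)C)C(C)C)cc1)C=C2O[Si](C)(OCC)OCC | intermediate (not isolated)
18 | (2S)-6,8-bis(3-methylbut-2-en-1-yl)-7-(triisopropylsilyloxy)-2-[4-(triisopropylsilyloxy)phenyl]chroman-4-one | CC(C)=CCc1cc2c(c(CC=C(C)C)c1O[Si](C(C)C)(C(C)C)C(C)C)O[C@H](c1ccc(O[Si](C(C)C)(C(C)C)C(C)C)cc1)CC2=O | intermediate
19 | (2S)-6,8-bis(3-methylbut-2-en-1-yl)-7-(triisopropylsilyloxy)-2-[4-(triisopropylsilyloxy)phenyl]-4-(trimethylsilyloxy)-2H-chromene | CC(C)=CCc1cc2c(c(CC=C(C)C)c1O[Si](C(C)C)(C(C)C)C(C)C)O[C@H](c1ccc(O[Si](C(C)C)(C(C)C)C(C)C)cc1)C=C2O[Si](C)(C)C | intermediate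
20 | 3,4-epoxide of 19: 3,4-epoxy-4-(trimethylsilyloxy)flavan carrying the same prenyl and TIPS groups, oxirane oxygen on the face anti to the 2-aryl group | CC(C)=CCc1cc2c(c(CC=C(C)C)c1O[Si](C(C)C)(C(C)C)C(C)C)O[C@H](c1ccc(O[Si](C(C)C)(C(C)C)C(C)C)cc1)[C@H]3O[C@@]23O[Si](C)(C)C | intermediate (not isolated)
21 | (2R,3R)-3-hydroxy-6,8-bis(3-methylbut-2-en-1-yl)-7-(triisopropylsilyloxy)-2-[4-(triisopropylsilyloxy)phenyl]chroman-4-one | CC(C)=CCc1cc2c(c(CC=C(C)C)c1O[Si](C(C)C)(C(C)C)C(C)C)O[C@H](c1ccc(O[Si](C(C)C)(C(C)C)C(C)C)cc1)[C@@H](O)C2=O | intermediate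
22 | Lespeflorin B2, (2R,3R)-3,7-dihydroxy-2-(4-hydroxyphenyl)-6,8-bis(3-methylbut-2-en-1-yl)chroman-4-one (2,3-trans) | CC(C)=CCc1cc2c(c(CC=C(C)C)c1O)O[C@H](c1ccc(O)cc1)[C@@H](O)C2=O | target

**Step count**

Total steps: 12. Longest linear sequence: 11 steps (steps 1–5 and 7–12, from resorcinol); the alkyne branch adds step 6.

**Steps most likely to fail**

Step 9. Hydride transfer to an electron-rich, hindered 2-aryl chromenone may be slow, facial discrimination may be poor, or some 1,2-reduction may occur. Fallback: from 16, an achiral and more reactive copper hydride (Cu(OAc)2, 1,2-bis(diphenylphosphino)benzene, PMHS, toluene, then dilute acid) should give the racemic flavanone F1. This is resolved kinetically by Noyori transfer hydrogenation (RuCl[(R,R)-TsDPEN](p-cymene), HCO2H/Et3N, stopped near half conversion), the catalyst enantiomer being the one that reduces the 2R ketone. The 2R ketone becomes the cis-(2R,4R)-flavan-4-ol F2, which is removed by chromatography, and the unreacted 2S ketone rejoins the route at 18.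

Step 7. Direct alkynylation before CO insertion (leading to a 2-arylbenzofuran), capture of the aroyl–palladium species by diethylamine (amide formation), or 5-exo closure may compete on the free iodoresorcinol. Fallback: from 8, whose phenols are still masked so that neither benzofuran nor aurone formation is open, carbonylative Sonogashira coupling with 11 (PdCl2(PPh3)2, Et3N, CO 5 bar, THF, 50 °C) should give the bis-MOM ynone F3. Diethylamine in ethanol at rt converts it into the bis-MOM enaminone F4, and 3 M HCl in methanol at 45 °C removes both MOM groups and closes ring C by addition–elimination. The route is rejoined at 15; if the 4'-TIPS ether is partly lost, step 8 restores it.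

Step 11. Oxygen transfer to the prenyl double bonds may compete with the slower-than-expected oxidation of the enol ether. Fallback: from 19, MeLi (THF, −78 °C) releases the lithium enolate F5, and the same oxaziridine is added at −78 °C, where enolate hydroxylation is fast and alkenes are untouched. The low temperature also holds back ring opening of the enolate, and an NH4Cl quench at −78 °C rejoins the route at 21.

**Further compounds**

F1 | step 9 | racemic 6,8-bis(3-methylbut-2-en-1-yl)-7-(triisopropylsilyloxy)-2-[4-(triisopropylsilyloxy)phenyl]chroman-4-one | CC(C)=CCc1cc2c(c(CC=C(C)C)c1O[Si](C(C)C)(C(C)C)C(C)C)OC(c1ccc(O[Si](C(C)C)(C(C)C)C(C)C)cc1)CC2=O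
F2 | step 9 | (2R,4R)-6,8-bis(3-methylbut-2-en-1-yl)-7-(triisopropylsilyloxy)-2-[4-(triisopropylsilyloxy)phenyl]chroman-4-ol (2,4-cis) | CC(C)=CCc1cc2c(c(CC=C(C)C)c1O[Si](C(C)C)(C(C)C)C(C)C)O[C@@H](c1ccc(O[Si](C(C)C)(C(C)C)C(C)C)cc1)C[C@H]2O
F3 | step 7 | 1-[2,4-bis(methoxymethoxy)-3,5-bis(3-methylbut-2-en-1-yl)phenyl]-3-[4-(triisopropylsilyloxy)phenyl]prop-2-yn-1-one | COCOc1c(CC=C(C)C)cc(C(=O)C#Cc2ccc(O[Si](C(C)C)(C(C)C)C(C)C)cc2)c(OCOC)c1CC=C(C)C
F4 | step 7 | (E)-3-(diethylamino)-1-[2,4-bis(methoxymethoxy)-3,5-bis(3-methylbut-2-en-1-yl)phenyl]-3-[4-(triisopropylsilyloxy)phenyl]prop-2-en-1-one | COCOc1c(CC=C(C)C)cc(C(=O)/C=C(/N(CC)CC)c2ccc(O[Si](C(C)C)(C(C)C)C(C)C)cc2)c(OCOC)c1CC=C(C)C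
F5 | step 11 | lithium enolate of 18, lithium (2S)-6,8-bis(3-methylbut-2-en-1-yl)-7-(triisopropylsilyloxy)-2-[4-(triisopropylsilyloxy)phenyl]-2H-chromen-4-olate | CC(C)=CCc1cc2c(c(CC=C(C)C)c1O[Si](C(C)C)(C(C)C)C(C)C)O[C@H](c1ccc(O[Si](C(C)C)(C(C)C)C(C)C)cc1)C=C2O[Li]
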